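**Strategy.** Everything rests on disconnecting the six hydroxyls that flank the hindered diaryl ether carbons: O–C-2 and O–C-6 of ring A and O–C-3 and O–C-5 of rings C and E (ether carbons C-1 of A, C-4 of C and E). One sixfold Baeyer–Villiger (Dakin-type) oxidation, with formate methanolysis in the same flask, converts six aryl–CHO groups into six aryl–OH groups. Its precursor is a hexa-aldehyde in which rings A, C and E are 2-aryloxyisophthalaldehydes and the ten other hydroxyls are methyl ethers. The same formyl pairs first activate a fluoride for SNAr, so each hindered ether forms easily; two Ullmann couplings join three dimers.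

Key step: step 14

Remark on the chemistry: the target has no stereocentre, so nothing has to be set or preserved. Rings are lettered A (2,4,6-trioxygenated end ring) to F (3,4,5-trioxygenated end ring). The hexa-aldehyde 16 and hexaphenol 18 reproduce the oxygen pattern of the target position by position.

Design choices: the phenol is carried through the radical bromination as its acetate, not as an ether, so the ring is not brominated. The temporary group on rings C and E is a methoxymethyl (MOM) ether, removed by dilute acid that leaves aldehydes, methyl ethers, diaryl ethers and the aryl iodide alone. In the key step the excess peracid is destroyed before the formates are cleaved.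

Step 1
Reactants: 1 4-fluoro-3,5-dimethylphenol
Product: 2 4-fluoro-3,5-dimethylphenyl acetate
Conditions: Ac2O, pyridine, DMAP (cat.), CH2Cl2, rt
Reagents that add atoms: acetic anhydride, CC(=O)OC(C)=O
Why: DMAP-catalysed O-acylation of a phenol is routine and turns the ring-activating hydroxyl into an ester that suppresses nuclear bromination in the next step.

Step 2
Reactants: 2 4-fluoro-3,5-dimethylphenyl acetate
Product: 3 3,5-bis(dibromomethyl)-4-fluorophenyl acetate
Conditions: NBS (4.6 equiv), AIBN (cat.), PhCF3, reflux, visible light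
Reagents that add atoms: N-bromosuccinimide, O=C1CCC(=O)N1Br
Why: Wohl–Ziegler radical bromination should take both benzylic methyl groups to the dibromomethyl stage, since a third bromination is slowed by the ortho fluorine and the two bromines already present, and the acetoxy ring is too electron-poor for electrophilic ring bromination.

Step 3
Reactants: 3 3,5-bis(dibromomethyl)-4-fluorophenyl acetate
Product: 5 2-fluoro-5-hydroxyisophthalaldehyde, via 4-fluoro-3,5-diformylphenyl acetate 4 (not isolated)
Conditions: HCO2H/H2O (88:12), reflux; then aq. HCl (2 M), 60 °C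
Reagents that add atoms: water, O
Why: Acid hydrolysis of the two benzal bromides gives dialdehyde 4 and acid-catalysed ester hydrolysis then frees the phenol, while the acidic medium keeps the doubly activated C–F bond safe from the SNAr that hydroxide or alkoxide would cause.

Step 4
Reactants: 5 2-fluoro-5-hydroxyisophthalaldehyde
Product: 6 2-fluoro-5-methoxyisophthalaldehyde
Conditions: MeI (3 equiv), K2CO3, MeCN, 0 °C to rt
Reagents that add atoms: iodomethane, CI
Why: Williamson ether synthesis, in which the phenoxide (whose para oxygen anion switches off SNAr at its own C–F bond) should be methylated by excess MeI faster than it can attack the fluoride of product already formed.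

Step 5
Reactants: 5 2-fluoro-5-hydroxyisophthalaldehyde
Product: 7 2-fluoro-5-(methoxymethoxy)isophthalaldehyde
Conditions: MOMCl (1.5 equiv), K2CO3, MeCN, 0 °C to rt
Reagents that add atoms: chloromethyl methyl ether, COCCl
Why: Williamson-type O-alkylation with the highly reactive chloromethyl ether gives the MOM acetal, which survives carbonate bases and copper catalysis.

Step 6
Reactants: 8 3,4,5-trimethoxyphenol
Product: 9 2-iodo-3,4,5-trimethoxyphenol
Conditions: NIS (1.0 equiv), MeCN, 0 °C, dark
Reagents that add atoms: N-iodosuccinimide, O=C1CCC(=O)N1I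
Why: Electrophilic aromatic iodination, in which C-2 and C-6 are the only free positions, equivalent and strongly activated (ortho to OH, para to OMe), so one equivalent of NIS at low temperature should give the mono-iodide.

Step 7
Reactants: 6 2-fluoro-5-methoxyisophthalaldehyde; 9 2-iodo-3,4,5-trimethoxyphenol
Product: 10 dimer AB, 2-(2-iodo-3,4,5-trimethoxyphenoxy)-5-methoxyisophthalaldehyde
Conditions: K2CO3, DMF, rt to 50 °C, argon
Reagents that add atoms: none
Why: SNAr through a Meisenheimer adduct, in which the fluoride flanked by two ortho formyl groups should be displaced by the phenoxide of 9 under mild carbonate conditions despite the ortho iodine, forming the hindered ring A–O–ring B ether.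

Step 8
Reactants: 7 2-fluoro-5-(methoxymethoxy)isophthalaldehyde; 9 2-iodo-3,4,5-trimethoxyphenol
Product: 11 dimer CD, 2-(2-iodo-3,4,5-trimethoxyphenoxy)-5-(methoxymethoxy)isophthalaldehyde
Conditions: K2CO3, DMF, rt to 50 °C, argon
Reagents that add atoms: none
Why: The same SNAr at the doubly formyl-activated fluoride forms the hindered ring C–O–ring D ether, and the MOM acetal is inert to carbonate.

Step 9
Reactants: 7 2-fluoro-5-(methoxymethoxy)isophthalaldehyde; 8 3,4,5-trimethoxyphenol
Product: 12 dimer EF, 5-(methoxymethoxy)-2-(3,4,5-trimethoxyphenoxy)isophthalaldehyde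
Conditions: K2CO3, DMF, rt, argon
Reagents that add atoms: none
Why: SNAr of the unhindered, electron-rich phenoxide of 8 on the doubly activated fluoride forms the ring E–O–ring F ether.

Step 10
Reactants: 12 dimer EF
Product: 13 5-hydroxy-2-(3,4,5-trimethoxyphenoxy)isophthalaldehyde (phenol EF)
Conditions: aq. HCl (3 M), THF, 50 °C
Reagents that add atoms: none
Why: Acid-catalysed hydrolysis of the formaldehyde mixed acetal frees the ring E phenol, and aldehydes, methyl ethers and the diaryl ether are inert to dilute aqueous acid.

Step 11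
Reactants: 13 phenol EF; 11 dimer CD
Product: 14 tetramer C–F tetra-aldehyde with MOM ether on ring C, 2-{2-[3,5-diformyl-4-(3,4,5-trimethoxyphenoxy)phenoxy]-3,4,5-trimethoxyphenoxy}-5-(methoxymethoxy)isophthalaldehyde
Conditions: CuI (20 mol%), N,N-dimethylglycine hydrochloride (40 mol%), Cs2CO3, 1,4-dioxane, 90 °C, argon
Reagents that add atoms: none
Why: Ullmann-type diaryl ether coupling under CuI/amino-acid catalysis, in which the unhindered, fairly acidic phenol of 13 should displace the aryl iodide of 11 (the most reactive halide, flanked by oxygen atoms that can assist copper), carbonate tolerates the non-enolisable aldehydes, and the low-polarity solvent holds back uncatalysed SNAr exchange at the formyl-activated ethers.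

Step 12
Reactants: 14 tetramer C–F MOM ether
Product: 15 tetramer C–F phenol, 2-{2-[3,5-diformyl-4-(3,4,5-trimethoxyphenoxy)phenoxy]-3,4,5-trimethoxyphenoxy}-5-hydroxyisophthalaldehyde
Conditions: aq. HCl (3 M), THF, 50 °C
Reagents that add atoms: none
Why: The same acid-catalysed acetal hydrolysis frees the ring C phenol without touching the four aldehydes, six methyl ethers or three diaryl ethers.

Step 13
Reactants: 15 tetramer C–F phenol; 10 dimer AB
Product: 16 hexamer hexa-aldehyde (rings A/C/E as 2-aryloxyisophthalaldehydes; ten methyl ethers)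
Conditions: CuI (20 mol%), N,N-dimethylglycine hydrochloride (40 mol%), Cs2CO3, 1,4-dioxane, 90 °C, argon
Reagents that add atoms: none
Why: A second Ullmann-type diaryl ether coupling of the same kind joins the ring C phenoxide to C-2 of ring B, completing the six-ring chain.

Step 14
Reactants: 16 hexamer hexa-aldehyde
Product: 18 hexamer hexaphenol (six free hydroxyls on rings A/C/E; ten methyl ethers), via hexamer hexa-formate 17 (not isolated)
Conditions: mCPBA (7.5 equiv), Na2HPO4, CH2Cl2, 0 °C to rt; Me2S; then MeOH, Et3N (cat.), rt, argon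
Reagents that add atoms: meta-chloroperoxybenzoic acid, OOC(=O)c1cccc(Cl)c1
Why: Each formyl group adds the peracid to give a Criegee adduct, the aryl carbon migrates to oxygen with loss of 3-chlorobenzoate, and the six aryl formates of 17 are transesterified by methanol once Me2S has reduced the excess peracid. The closest known reaction is the Baeyer–Villiger (Dakin-type) oxidation of ortho-alkoxy- and ortho-aryloxybenzaldehydes to phenols, applied here six times in one flask. No ring is closed and no stereocentre is created. Aryl rather than hydride migration is needed at every aldehyde; it is secured by the ether oxygen ortho to each migrating carbon (on C-1 of ring A, C-4 of rings C and E), whose lone pair stabilises the positive charge building up on the migrating ring, and each formate formed makes its ring richer for the second migration. Carbonyl oxidation must also beat oxidation of the methoxylated rings B, D and F, which the phosphate buffer (no strong acid to activate the peracid), the small excess of oxidant and the low temperature should ensure. The new, oxidation-prone phenols stay masked as formates until no peracid is left.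

Step 15
Reactants: 18 hexamer hexaphenol
Product: 19 CNP0218077.0 (hexadecahydroxy hexamer)
Conditions: BBr3 (30 equiv), CH2Cl2, −78 °C to rt, argon; then degassed H2O, 0 °C; Sephadex LH-20 under argon
Reagents that add atoms: none
Why: Lewis acid-mediated aryl methyl ether cleavage, in which BBr3 coordinates each methoxy oxygen and bromide attacks the methyl carbon (SN2), so the sp2 C–O bonds of the five diaryl ethers stay intact and aqueous work-up of the borates should free all sixteen hydroxyls.

**Compound list**

1 | 4-fluoro-3,5-dimethylphenol | Cc1cc(O)cc(C)c1F | starting material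
2 | 4-fluoro-3,5-dimethylphenyl acetate | CC(=O)Oc1cc(C)c(F)c(C)c1 | intermediate
3 | 3,5-bis(dibromomethyl)-4-fluorophenyl acetate | CC(=O)Oc1cc(C(Br)Br)c(F)c(C(Br)Br)c1 | intermediate
4 | 4-fluoro-3,5-diformylphenyl acetate | CC(=O)Oc1cc(C=O)c(F)c(C=O)c1 | intermediate (not isolated)
5 | 2-fluoro-5-hydroxyisophthalaldehyde | Oc1cc(C=O)c(F)c(C=O)c1 | intermediate
6 | 2-fluoro-5-methoxyisophthalaldehyde | COc1cc(C=O)c(F)c(C=O)c1 | intermediate
7 | 2-fluoro-5-(methoxymethoxy)isophthalaldehyde | COCOc1cc(C=O)c(F)c(C=O)c1 | intermediate
8 | 3,4,5-trimethoxyphenol | COc1cc(O)cc(OC)c1OC | starting material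
9 | 2-iodo-3,4,5-trimethoxyphenol | COc1cc(O)c(I)c(OC)c1OC | intermediate
10 | dimer AB, 2-(2-iodo-3,4,5-trimethoxyphenoxy)-5-methoxyisophthalaldehyde | COc1cc(C=O)c(Oc2cc(OC)c(OC)c(OC)c2I)c(C=O)c1 | intermediate
11 | dimer CD, 2-(2-iodo-3,4,5-trimethoxyphenoxy)-5-(methoxymethoxy)isophthalaldehyde | COCOc1cc(C=O)c(Oc2cc(OC)c(OC)c(OC)c2I)c(C=O)c1 | intermediate
12 | dimer EF, 5-(methoxymethoxy)-2-(3,4,5-trimethoxyphenoxy)isophthalaldehyde | COCOc1cc(C=O)c(Oc2cc(OC)c(OC)c(OC)c2)c(C=O)c1 | intermediate
13 | phenol EF, 5-hydroxy-2-(3,4,5-trimethoxyphenoxy)isophthalaldehyde | Oc1cc(C=O)c(Oc2cc(OC)c(OC)c(OC)c2)c(C=O)c1 | intermediate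
14 | tetramer C–F tetra-aldehyde, MOM ether on ring C | COCOc1cc(C=O)c(Oc2cc(OC)c(OC)c(OC)c2Oc2cc(C=O)c(Oc3cc(OC)c(OC)c(OC)c3)c(C=O)c2)c(C=O)c1 | intermediate
15 | tetramer C–F tetra-aldehyde, free phenol on ring C | Oc1cc(C=O)c(Oc2cc(OC)c(OC)c(OC)c2Oc2cc(C=O)c(Oc3cc(OC)c(OC)c(OC)c3)c(C=O)c2)c(C=O)c1 | intermediate
16 | hexamer hexa-aldehyde (rings A, C, E as 2-aryloxyisophthalaldehydes; ten methyl ethers) | COc1cc(C=O)c(Oc2cc(OC)c(OC)c(OC)c2Oc2cc(C=O)c(Oc3cc(OC)c(OC)c(OC)c3Oc3cc(C=O)c(Oc4cc(OC)c(OC)c(OC)c4)c(C=O)c3)c(C=O)c2)c(C=O)c1 | intermediate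
17 | hexamer hexa-formate (each formyl of 16 replaced by O–CHO) | COc1cc(OC=O)c(Oc2cc(OC)c(OC)c(OC)c2Oc2cc(OC=O)c(Oc3cc(OC)c(OC)c(OC)c3Oc3cc(OC=O)c(Oc4cc(OC)c(OC)c(OC)c4)c(OC=O)c3)c(OC=O)c2)c(OC=O)c1 | intermediate (not isolated)
18 | hexamer hexaphenol (free hydroxyls at C-2/C-6 of ring A and C-3/C-5 of rings C and E; ten methyl ethers) | COc1cc(O)c(Oc2cc(OC)c(OC)c(OC)c2Oc2cc(O)c(Oc3cc(OC)c(OC)c(OC)c3Oc3cc(O)c(Oc4cc(OC)c(OC)c(OC)c4)c(O)c3)c(O)c2)c(O)c1 | intermediate
19 | CNP0218077.0 | Oc1cc(O)c(Oc2cc(O)c(O)c(O)c2Oc2cc(O)c(Oc3cc(O)c(O)c(O)c3Oc3cc(O)c(Oc4cc(O)c(O)c(O)c4)c(O)c3)c(O)c2)c(O)c1 | target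

**Step count**

Total steps: 15. Longest linear sequence: 11 steps (steps 1, 2, 3, 5, 9, 10, 11, 12, 13, 14, 15, from 1 to 19).

**Steps most likely to fail**

The first risk is step 14. Some of the six Criegee adducts may undergo hydride instead of aryl migration, ending as carboxylic acids. The oxidation may also stall before all six aldehydes have reacted, or the peracid may begin to oxidise the methoxylated rings during the long exposure. The fallback removes the hydride option by going through methyl ketones. It sets out from 16: sixfold Grignard addition (MeMgBr, THF, −78 to 0 °C) should give the hexakis(1-hydroxyethyl) hexamer F1 as a diastereomer mixture whose stereocentres are erased in the next step. Dess–Martin oxidation (CH2Cl2, rt) should give the hexa-acetyl hexamer F2. Baeyer–Villiger oxidation of the aryl methyl ketones (mCPBA, CF3CO2H cat., CH2Cl2, rt), in which aryl always out-migrates methyl, should give the hexa-acetate F3. Methanolysis (K2CO3, degassed MeOH, rt) returns to the route at 18.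

The second risk is step 13. Carbon–oxygen bond formation at the electron-rich C–I bond, which is flanked by a methoxy group and a bulky diformylaryloxy group, may be slow. Protodeiodination and phenoxide attack at the formyl-activated ether carbons (ether exchange) could then take over. The fallback makes the hindered ring A–O–ring B ether last, by SNAr, and uses a small iodide partner without aldehydes or an activated ether. It sets out from 15 and 9. Iodophenol 9 is capped (MOMCl, K2CO3, MeCN) as 2-iodo-3,4,5-trimethoxy-1-(methoxymethoxy)benzene F4. Ullmann coupling of 15 with F4 (CuI, N,N-dimethylglycine hydrochloride, Cs2CO3, dioxane, 90 °C) should give the rings B–F pentamer MOM ether F5. Dilute HCl in THF frees the rings B–F pentamer phenol F6. SNAr of F6 on fluoride 6 (K2CO3, DMF) returns to the route at 16.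

The third risk is step 11, for the same reason: slow coupling at the di-ortho-substituted iodide of 11 lets deiodination and ether exchange compete. The fallback again moves the hindered ether formation to an SNAr. It sets out from 13. Ullmann coupling of 13 with 2-iodo-3,4,5-trimethoxy-1-(methoxymethoxy)benzene F4 (same copper system) should give the rings D–F trimer MOM ether F7. Dilute HCl in THF gives the rings D–F trimer phenol F8. SNAr of F8 on fluoride 7 (K2CO3, DMF) returns to the route at 14.

**Further compounds**

F1 | step 14 | hexakis(1-hydroxyethyl) hexamer (each CHO of 16 as CH(OH)CH3; diastereomer mixture) | COc1cc(C(C)O)c(Oc2cc(OC)c(OC)c(OC)c2Oc2cc(C(C)O)c(Oc3cc(OC)c(OC)c(OC)c3Oc3cc(C(C)O)c(Oc4cc(OC)c(OC)c(OC)c4)c(C(C)O)c3)c(C(C)O)c2)c(C(C)O)c1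
F2 | step 14 | hexa-acetyl hexamer (each CHO of 16 as COCH3) | COc1cc(C(C)=O)c(Oc2cc(OC)c(OC)c(OC)c2Oc2cc(C(C)=O)c(Oc3cc(OC)c(OC)c(OC)c3Oc3cc(C(C)=O)c(Oc4cc(OC)c(OC)c(OC)c4)c(C(C)=O)c3)c(C(C)=O)c2)c(C(C)=O)c1
F3 | step 14 | hexa-acetate of hexaphenol 18 | COc1cc(OC(C)=O)c(Oc2cc(OC)c(OC)c(OC)c2Oc2cc(OC(C)=O)c(Oc3cc(OC)c(OC)c(OC)c3Oc3cc(OC(C)=O)c(Oc4cc(OC)c(OC)c(OC)c4)c(OC(C)=O)c3)c(OC(C)=O)c2)c(OC(C)=O)c1
F4 | step 13 | 2-iodo-3,4,5-trimethoxy-1-(methoxymethoxy)benzene | COCOc1cc(OC)c(OC)c(OC)c1I
F5 | step 13 | rings B–F pentamer tetra-aldehyde, MOM ether at C-1 of ring B | COCOc1cc(OC)c(OC)c(OC)c1Oc1cc(C=O)c(Oc2cc(OC)c(OC)c(OC)c2Oc2cc(C=O)c(Oc3cc(OC)c(OC)c(OC)c3)c(C=O)c2)c(C=O)c1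
F6 | step 13 | rings B–F pentamer tetra-aldehyde, free phenol at C-1 of ring B | Oc1cc(OC)c(OC)c(OC)c1Oc1cc(C=O)c(Oc2cc(OC)c(OC)c(OC)c2Oc2cc(C=O)c(Oc3cc(OC)c(OC)c(OC)c3)c(C=O)c2)c(C=O)c1
F7 | step 11 | rings D–F trimer dialdehyde, MOM ether at C-1 of ring D | COCOc1cc(OC)c(OC)c(OC)c1Oc1cc(C=O)c(Oc2cc(OC)c(OC)c(OC)c2)c(C=O)c1
F8 | step 11 | rings D–F trimer dialdehyde, free phenol at C-1 of ring D | Oc1cc(OC)c(OC)c(OC)c1Oc1cc(C=O)c(Oc2cc(OC)c(OC)c(OC)c2)c(C=O)c1
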